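The constant I wanted from the runs was the ratio of two half-lives: that of the left-handed substrate and that of the right-handed substrate, each against the single-handed partner that I took the solid reagent to supply. I assumed that both substrates meet the same partner at the same moment, so the ratio of the two half-lives can be read without knowing the partner's level.

| flask | left-handed substrate | right-handed substrate | solid reagent | remark | time |
|---|---|---|---|---|---|
| blue | 10 mM | 10 mM | 22 mM | run made earlier |  |
| grey | 40 mM | 40 mM | 22 mM | run made earlier |  |
| flask | 20 mM | 20 mM | 22.0 mM |  | 25 min |

| run | time / min | left-handed product / % | right-handed product / % | left-handed substrate / % |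
|---|---|---|---|---|
| blue | 3.00 | 2.5 | 0 | 48.7 |
| blue | 6.00 | 5.3 | 0.8 | 44.3 |
| blue | 10.0 | 10.5 | 2.3 | 38.4 |
| blue | 12.0 | 13.6 | 3.2 | 35.5 |
| blue | 15.0 | 16.2 | 4.1 | 31.5 |
| grey | 1.33 | 0 | 0.6 | 48.8 |
| grey | 4.00 | 2.3 | 0.3 | 47.4 |
| grey | 8.00 | 5.5 | 0.6 | 44.3 |
| grey | 10.0 | 7.0 | 1.9 | 42.7 |
| grey | 15.0 | 10.9 | 3.1 | 38.7 |

(scatter of a reading: 0.5 percentage points)

- partner is single-handed; left-handed substrate and right-handed substrate are mirror images of each other, charged as a racemate, each of them at the stated concentration
- given per volume of solution although it is solid: solid reagent
- at the start none of the solid reagent is in solution
- an excess is the difference of the two amounts in percent of their sum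
- an excess is below zero if the other one leads
- the handed part of partner does not stay in what it makes, so the products of the two hands are mirror images too

- excess of left-handed product over right-handed product in the product at 30 s
- excess of left-handed product over right-handed product in the product at 25 min
- part of the left-handed substrate and right-handed substrate charged together that has reacted at 25 min

Logarithms do this. I took the last reading of each run, with the right-handed substrate as what the balance leaves, and summed over the blue and grey runs:

ln(charged c / remaining c), left-handed substrate: 0.718

ln(charged c / remaining c), right-handed substrate: 0.0922

s = 7.79

This s is the selectivity factor, the log of the part of left-handed substrate left divided by the log of the part of right-handed substrate left. It is a rough reading, since its denominator is small.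

At 30 s, earlier than any reading, both substrates stand near their charge, so I expected the products to form in the ratio s:

excess = (s − 1)/(s + 1) = 77.3 %

The forecast gave an excess of 85 % at 30 s, above my figure, then an excess of 49 % with 28 % reacted at 25 min; it took the later increments of product to suggest a “less selective path growing as reagent accumulates”.

The flask gave an excess of 76.6 % at 30 s, then an excess of 44.9 % with 30.0 % reacted at 25 min.

    partner + left-handed substrate → left-handed product (k = 9.27 /M/min)
    partner + right-handed substrate → right-handed product (k = 1.20 /M/min)
    solid reagent ⇌ partner, rate k3*(cs3 - [partner]) while solid is left; crystals form when [partner] > cs3 (solubility = 6.90 mM, k = 0.194 /min)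
    partner ⇌ dormant form (K = 1.17, k = 0.0510 /min)
    left-handed product ⇌ right-handed product (k = 0.0193 /min)

At 25 min this flask kept 49 % of its left-handed substrate, less than the 91 % of its right-handed substrate, both unbound, and s turns the first figure into 91.2 % for the second. The neighbouring flask with 13 mM of solid reagent kept 57 % of its left-handed substrate, which s turns into 93.0 %, and its right-handed substrate stood at 93 %.

(The runs were generated by integration from invented constants; the scatter is artificial.)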